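## The problem

The target (32) is a sesquilignan: a cis-fused 3,7-dioxabicyclo[3.3.0]octane carrying a syringyl ring at C7 and a guaiacyl ring at C7', both exo, whose guaiacyl 4-oxygen is bonded to C8'' of an erythro guaiacylglycerol unit (lignan locants: C7–C9 syringyl unit, C7'–C9' central guaiacyl unit, C7''–C9'' glycerol arm; ring A is the tetrahydrofuran holding C7 and the O–C9' bond, ring B the one holding C7' and the O–C9 bond). The core has four contiguous stereocentres (7R,8S,7'R,8'S) and the arm two more (7''R,8''S). An aromatic ring separates the two sets, so the arm must be made enantiopure on its own and joined convergently, whereas inside the core C8 and C8' can be set first and then direct C7 and C7'. The two halves of the core differ, so the construction has to tell C7/C8/C9 from C7'/C8'/C9'. Three para-oxygenated benzylic C–O bonds (C7, C7', C7'') are the weak points: they ionise in acid (furofuran to its epi series, erythro to threo in the arm), open through quinone methides once the phenols are free, and can be hydrogenolysed. The customary acid-driven furofuran closure therefore cannot be used with the arm in place, and both benzylic carbinols must be correct before a retentive closure. The enabling feature is the C8–C8' bond: with C9' read as a lactone carbonyl and C9 as an acetal carbon, it is the α,β-bond of a 5-alkoxybutenolide (C8 = β, C8' = α). Since C7 and C8 are both acceptors in a normal C6–C3 unit, C7 must arrive as an acyl anion equivalent, and the enolate left at C8' can then take the guaiacyl aldehyde carbon C7'.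

## Retrosynthesis

**32 back to 31 and 30 (protecting groups only).** The phenols are carried as benzyl ethers and the arm diol as an acetonide. Benzyl ethers withstand organolithiums, hydrides and thiophilic metal salts. The acetonide ties up O7'', so the arm's benzylic carbon can be neither sulfonylated nor ionised during ring closure. Three benzylic C–O bonds must be spared on the way forward, so the acetonide is hydrolysed while the phenols are still capped (31) and neutral hydrogenolysis comes last.

**30 back to 28 (O7–C9' and O7'–C9).** The ether bonds are cut at the primary carbons, not at the benzylic ones. The benzylic C–O bonds then pass unchanged from carbinol to ether, so C7 and C7' are carried over with retention and no benzylic cation is needed. 28 is an acyclic 1,4-diaryl-2,3-bis(hydroxymethyl)butane-1,4-diol. The forward reaction must activate only the two primary hydroxyls (bis-mesylate 29) and let each benzylic hydroxyl close a five-membered ring.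

**28 back to 26 (C–H bonds at C7, C9 and C9'; loss of the auxiliary).** All four oxygens of 28 are already in 26: the C7 ketone, the C7' carbinol, the lactone carbonyl C9' and the acetal carbon C9. One hydride operation returns 28 and the auxiliary alcohol 3. The substrate does not bias the C7 carbonyl faces in a predictable way, so the ketone is reduced first under reagent control (27, not isolated) and the lactone and acetal afterwards.

**26 back to 25 (C7=O from the C7 dithiane).** The dithiane is both the umpolung device and the carbonyl protecting group. The ketone is unmasked only after the enolate chemistry is over, so C7 is never electrophilic while C8' is nucleophilic, and C8 becomes epimerisable only one step before it is fixed.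

**25 back to 7, 4 and 21 (C7–C8 and C8'–C7').** This is the central cut. Cutting C8–C8' instead would need a crossed enolate coupling of two different halves, and cutting only one of the two bonds would give up the one-flask union. The three pieces are simple: 7 is achiral, 4 has one controlling stereocentre, and 21 carries the finished arm. The forward reaction must give 1,4-addition of the lithiated dithiane 22 anti to the menthyloxy group, enolate capture anti to the new C8 substituent, and the syn aldol relation at C7'. The last point is asked of the counter-ion: the lithium enolate 23 is exchanged for the titanium enolate 24 before 21 is added.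

**4 back to 2 and 3; 2 back to 1.** The acetal stereocentre comes from crystallisation of the menthyl acetal; the hydroxybutenolide comes from photooxygenation of furfural.

**7 back to 6 and 5.** Benzylation and dithioacetalisation of syringaldehyde.

**21 back to 19 (formyl carbon).** The aldehyde is introduced last, from the aryl bromide through the aryllithium 20, because a free formyl group would not survive the enolate chemistry that builds the arm.

**19 back to 18, 17 and 16 (inversion at C7'').** The auxiliary-controlled aldol reliably gives the threo arrangement. The erythro arm is therefore reached by inverting the benzylic carbinol (bis-ester 17, diol 18) before the acetonide locks it.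

**16 back to 15, then 12 and 13 (C7''–C8''); 12 back to 9 and 10; 9 back to 8.** Cutting C7''–C8'' as an aldol joins the outer guaiacyl aldehyde 13 to an aryloxyacetyl imide that already holds the C8''–O–aryl bond. The neighbouring cut at C8''–O would need a separately prepared, differentially protected erythro triol and an etherification at a hindered secondary carbon.

## Roads not taken

Alternative 1: The C7'–C8' bond is cut last and made by light. Ring A is built first as the trans-disubstituted tetrahydrofuran-3-one A1, whose C8 side chain is a CH2–O–CH2 ether to the silylated guaiacyl ring. Irradiation excites the C8' ketone, which abstracts a benzylic hydrogen from C7'; the 1,5-biradical collapses to the C7'–C8' bond and closes ring B, giving the 8'-hydroxy furofuran A2.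

- Merits: the most hindered bond forms without any polar reagent, the key step closes a ring, and the cis fusion follows from geometry.
- Weak points:
  - The γ-hydrogens on C9 are activated by the ether oxygen and lie in the favoured six-membered transition state, so cleavage and cyclobutanol formation compete with the seven-membered abstraction at C7'.
  - Nothing obvious biases C7' in the biradical collapse.
  - A2 carries a tertiary hydroxyl at the ring fusion that 32 lacks, so a radical deoxygenation must follow.
  - A1 needs its own asymmetric synthesis, with C8 epimerisable next to the ketone.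
  - The arm would be attached late, at a secondary carbon, in the presence of the benzylic ethers.
- Comparison: Alternative 1 is better in closing a ring in the key step. The chosen plan sets against this the correct oxidation level at C8', known facial control at C8 and C8', and an arm that arrives finished.

Alternative 2: The lactone bonds O7–C9' and O7'–C9 and the two carbinol hydrogens are cut together. The diaroylsuccinate A3 is reduced with RuCl(p-cymene)(TsDPEN) (divalent ruthenium) and HCO2H/Et3N while C8 and C8' equilibrate, and each new hydroxyl lactonises across the C8–C8' bond to give the bislactone A4.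

- Merits: catalytic, no auxiliary, and four stereocentres and two rings from one step. Both benzylic centres are set by one reagent in the same sense; here this road is better than the chosen plan, which sets C7' by aldol diastereoselection and C7 by a separate catalyst-controlled reduction.
- Weak points:
  - The unsymmetrical A3 needs a crossed union of two different aroylacetate units.
  - The dynamic resolution must select the threo succinate over the erythro form at both ends.
  - A4 still needs hydride reduction and the same retentive closure.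
  - The allyl-protected phenol means the arm is built late, with C8''–O formed at a secondary carbon.
- Comparison: the chosen plan sets against this a dependable three-component assembly of two different halves and a pre-installed arm.

Alternative 3: The ether bonds O9'–C7 and O9–C7' are cut and traced to a stored bis-electrophile, the all-trans cyclobutane A5, a crossed head-to-head photodimer. Two-electron oxidation of the free syringyl phenol with PhI(OAc)2 breaks the C7–C7' bond; the hydroxymethyl groups trap the quinone methide and the benzylic cation to give the furofuran A6.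

- Merits: both rings close in one step, the C8/C8' relation is locked in the four-membered ring, and on paper it is the shortest route to the core.
- Weak points:
  - A crossed, head-to-head, all-trans and enantioselective [2+2] dimerisation of two different cinnamyl alcohols is unsolved without a template.
  - C7 and C7' are set only in the trapping step, where exo and endo capture compete.
  - The oxidant meets two further electron-rich rings.
  - A6 has the wrong phenol free, so protecting groups must be exchanged before the arm can be attached late.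
- Comparison: Alternative 3 wins on step count for the core. The chosen plan sets against this predictable absolute and relative control at every centre.

Key step: step 13

Assumption: 8, 10 and 13 are taken as catalogue compounds.

Abbreviations in names: ArS = 4-(benzyloxy)-3,5-dimethoxyphenyl; ArG = 4-{[(4R,5S)-4-[4-(benzyloxy)-3-methoxyphenyl]-2,2-dimethyl-1,3-dioxan-5-yl]oxy}-3-methoxyphenyl; Men = (1S,2R,5S)-2-isopropyl-5-methylcyclohexyl.

## Steps

Step 1
Reactants: 1 furfural
Product: 2 5-hydroxyfuran-2(5H)-one (racemic hemiacetal)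
Conditions: O2, rose bengal (cat.), hν (visible), MeOH, rt
Reagents that add atoms: dioxygen, O=O
Why: Dye-sensitised photooxygenation: singlet oxygen adds [4+2] to the furan and methanol cleaves the endoperoxide with loss of the formyl carbon as methyl formate, leaving the hydroxybutenolide.

Step 2
Reactants: 2 5-hydroxyfuran-2(5H)-one; 3 (+)-menthol
Product: 4 (5S)-5-{[(1S,2R,5S)-2-isopropyl-5-methylcyclohexyl]oxy}furan-2(5H)-one
Conditions: camphorsulfonic acid (cat.), toluene, reflux (Dean–Stark); crystallisation from petroleum ether with acid-catalysed epimerisation of the mother liquor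
Reagents that add atoms: none
Why: Acid-catalysed acetalisation gives both C5 epimers, which interconvert through the oxocarbenium ion; crystallisation-induced diastereomer transformation should deliver the (5S) epimer of the d-menthyl series, the mirror image of the well-known l-menthyl case.

Step 3
Reactants: 5 syringaldehyde
Product: 6 4-(benzyloxy)-3,5-dimethoxybenzaldehyde
Conditions: BnBr, K2CO3, DMF, 60 °C
Reagents that add atoms: benzyl bromide, BrCc1ccccc1
Why: Williamson etherification of the acidic, hindered phenoxide with a reactive benzylic halide.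

Step 4
Reactants: 6 4-(benzyloxy)-3,5-dimethoxybenzaldehyde
Product: 7 2-[4-(benzyloxy)-3,5-dimethoxyphenyl]-1,3-dithiane
Conditions: HS(CH2)3SH, I2 (10 mol %), CH2Cl2, rt
Reagents that add atoms: propane-1,3-dithiol, SCCCS
Why: Iodine-catalysed dithioacetalisation of an aromatic aldehyde; the mild catalyst avoids the Lewis acid and thiol combination that can cleave benzyl ethers.

Step 5
Reactants: 8 4-bromo-2-methoxyphenol
Product: 9 (4-bromo-2-methoxyphenoxy)acetic acid
Conditions: BrCH2CO2H, NaOH, H2O, reflux; then HCl
Reagents that add atoms: bromoacetic acid, OC(=O)CBr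
Why: Williamson etherification of the phenoxide with bromoacetate in water, the classical route to aryloxyacetic acids.

Step 6
Reactants: 9 (4-bromo-2-methoxyphenoxy)acetic acid; 10 (R)-4-benzyloxazolidin-2-one
Product: 12 (R)-4-benzyl-3-[(4-bromo-2-methoxyphenoxy)acetyl]oxazolidin-2-one, via mixed pivalic anhydride 11 (not isolated)
Conditions: t-BuCOCl, Et3N, THF, −20 °C; then 10, LiCl, rt
Reagents that add atoms: none
Why: N-Acylation of the oxazolidinone through the mixed anhydride, with LiCl activation; attack goes to the less hindered aryloxyacetyl carbonyl.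

Step 7
Reactants: 12 (R)-4-benzyl-3-[(4-bromo-2-methoxyphenoxy)acetyl]oxazolidin-2-one; 13 4-(benzyloxy)-3-methoxybenzaldehyde
Product: 15 (R)-4-benzyl-3-[(2R,3S)-3-[4-(benzyloxy)-3-methoxyphenyl]-2-(4-bromo-2-methoxyphenoxy)-3-hydroxypropanoyl]oxazolidin-2-one, via Z-boron enolate 14 (not isolated)
Conditions: Bu2BOTf, iPr2NEt, CH2Cl2, −78 → 0 °C; 13, −78 → 0 °C; pH 7 buffer, MeOH, H2O2
Reagents that add atoms: none
Why: Evans syn-aldol of an aryloxyacetyl imide: the Z-boron enolate reacts through a Zimmerman–Traxler chair on the face away from the auxiliary benzyl group, setting C8'' and C7'' as (2R,3S), which is the threo arrangement in lignan terms.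

Step 8
Reactants: 15 syn-aldol imide
Product: 16 (1S,2S)-1-[4-(benzyloxy)-3-methoxyphenyl]-2-(4-bromo-2-methoxyphenoxy)propane-1,3-diol (threo)
Conditions: LiBH4, MeOH (1 equiv), THF, 0 °C
Reagents that add atoms: none
Why: Reductive cleavage of the N-acyl oxazolidinone at the exocyclic carbonyl gives the primary alcohol and returns the auxiliary; the aryl bromide and both stereocentres are untouched.

Step 9
Reactants: 16 threo diol
Product: 17 (1R,2S)-1-[4-(benzyloxy)-3-methoxyphenyl]-2-(4-bromo-2-methoxyphenoxy)propane-1,3-diyl bis(4-nitrobenzoate) (erythro)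
Conditions: 4-O2NC6H4CO2H, PPh3, DIAD (3 equiv each), THF, 0 °C → rt
Reagents that add atoms: 4-nitrobenzoic acid, OC(=O)c1ccc(cc1)[N+](=O)[O-]
Why: Mitsunobu esterification: the primary hydroxyl is acylated, and the benzylic alkoxyphosphonium is displaced by the acidic carboxylate with inversion at C7'', converting threo into erythro.

Step 10
Reactants: 17 erythro bis(4-nitrobenzoate)
Product: 18 (1R,2S)-1-[4-(benzyloxy)-3-methoxyphenyl]-2-(4-bromo-2-methoxyphenoxy)propane-1,3-diol (erythro)
Conditions: K2CO3 (cat.), MeOH/THF, rt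
Reagents that add atoms: none
Why: Base-catalysed transesterification removes both activated esters; with the phenol benzylated no quinone methide can form, so the erythro configuration should hold.

Step 11
Reactants: 18 erythro diol
Product: 19 (4R,5S)-4-[4-(benzyloxy)-3-methoxyphenyl]-5-(4-bromo-2-methoxyphenoxy)-2,2-dimethyl-1,3-dioxane (trans)
Conditions: Me2C(OMe)2, pyridinium p-toluenesulfonate (cat.), acetone, rt
Reagents that add atoms: 2,2-dimethoxypropane, COC(C)(C)OC
Why: Transketalisation of the 1,3-diol; the erythro isomer gives the trans-diequatorial dioxane, and the weak acid avoids ionising the benzylic carbinol.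

Step 12
Reactants: 19 aryl bromide acetonide
Product: 21 4-{[(4R,5S)-4-[4-(benzyloxy)-3-methoxyphenyl]-2,2-dimethyl-1,3-dioxan-5-yl]oxy}-3-methoxybenzaldehyde, via aryllithium 20 (not isolated)
Conditions: n-BuLi, THF, −78 °C; DMF, −78 → 0 °C; aq NH4Cl
Reagents that add atoms: N,N-dimethylformamide, CN(C)C=O
Why: Bromine–lithium exchange followed by formylation with DMF (Bouveault aldehyde synthesis); exchange at −78 °C is much faster than any deprotonation of the acetonide or benzyl ether.

Step 13
Reactants: 7 2-[4-(benzyloxy)-3,5-dimethoxyphenyl]-1,3-dithiane; 4 (5S)-5-(menthyloxy)furan-2(5H)-one; 21 arm aldehyde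
Product: 25 (3R,4S,5S)-4-(2-ArS-1,3-dithian-2-yl)-3-[(R)-hydroxy(ArG)methyl]-5-(MenO)dihydrofuran-2(3H)-one, via 2-lithiodithiane 22 (not isolated), via lithium lactone enolate 23 (not isolated), via triisopropoxytitanium lactone enolate 24 (not isolated)
Conditions: 7, n-BuLi, THF, −40 °C; 4, −78 °C; ClTi(OiPr)3, −78 °C; 21, −78 → −40 °C; aq NH4Cl
Reagents that add atoms: none
Why: Tandem conjugate addition–aldol with a lithiated 2-aryl-1,3-dithiane as acyl anion equivalent (Corey–Seebach umpolung), the reaction type known for 5-alkoxyfuran-2(5H)-ones with aldehyde capture of the enolate. The soft, delocalised anion 22 adds 1,4 to C8 of 4 on the face opposite the menthyloxy group, so the acetal carbon C9 alone sets C8 (8S). The lithium enolate 23 is converted with ClTi(OiPr)3 into the titanium enolate 24, which attacks the aldehyde carbon of 21 on the ring face opposite the bulky dithianyl group, so C8 sets C8' and the lactone becomes trans,trans. C7' is set by simple diastereoselection: ring-constrained enolates react mainly to anti aldols as lithium enolates through the chair transition state, whereas their trialkoxytitanium enolates are known to give syn aldols with aryl aldehydes, and the syn adduct is the required 7'R isomer. No ring closes; the C7–C8 and C8'–C7' bonds and three stereocentres form in one flask. The step needs 1,4- over 1,2-addition, complete facial control at C8 and C8' and useful syn selectivity at C7'; the first comes from the stabilised aryl dithiane anion at low temperature, the second from the single acetal stereocentre of 4, the third from the titanium counter-ion. The covalent titanium aldolate should also resist retro-aldol better than a lithium aldolate, and 25 is purified by chromatography so that only the 7'R carbinol goes forward.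

Step 14
Reactants: 25 syn aldol adduct
Product: 26 (3R,4S,5S)-4-(ArS-carbonyl)-3-[(R)-hydroxy(ArG)methyl]-5-(MenO)dihydrofuran-2(3H)-one
Conditions: Hg(ClO4)2·3H2O, CaCO3, THF/H2O, 0 °C → rt
Reagents that add atoms: water, O
Why: Thioacetal hydrolysis driven by thiophilic divalent mercury; CaCO3 buffers the perchloric acid so that the acetonide and the menthyl acetal survive, and the trans relation of the C8 and C8' branches disfavours hemiketal formation with the C7' hydroxyl, which would need a trans-fused bicyclo[3.3.0] ring system.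

Step 15
Reactants: 26 keto lactone
Product: 28 (1R,2S,3S,4R)-1-ArS-4-ArG-2,3-bis(hydroxymethyl)butane-1,4-diol, via diol lactone 27 (not isolated)
Conditions: 2-methyl-CBS-oxazaborolidine (20 mol %, enantiomer giving the 7R carbinol), BH3·SMe2, THF, −20 °C; then LiAlH4, 0 °C → rt; aq KNaC4H4O6
Reagents that add atoms: none
Why: Corey–Bakshi–Shibata reduction sets C7 under reagent control (aryl as the large group; the catalyst enantiomer that gives the 7R carbinol is chosen by trial); LiAlH4 then reduces the lactone carbonyl C9' and, through the ring-opened hemiacetal, the acetal carbon C9, releasing menthol. The transient C9 aldehyde is reduced faster than C8 can epimerise.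

Step 16
Reactants: 28 tetraol
Product: 30 (1S,2R,5S,6R)-2-ArS-6-ArG-3,7-dioxabicyclo[3.3.0]octane, via bis-mesylate 29 (not isolated)
Conditions: MsCl (2.2 equiv), pyridine, CH2Cl2, −20 °C → rt
Reagents that add atoms: none
Why: Selective sulfonylation of the two primary hydroxyls followed by double intramolecular Williamson etherification (5-exo-tet): O7 displaces the C9' mesylate (ring A) and O7' the C9 mesylate (ring B), with retention at both benzylic carbons. The cis fusion is the only one possible for the 8S,8'S backbone, and the acetonide keeps O7'' out of the reaction.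

Step 17
Reactants: 30 protected furofuran
Product: 31 (1R,2S)-1-[4-(benzyloxy)-3-methoxyphenyl]-2-{4-[(1S,2R,5S,6R)-6-ArS-3,7-dioxabicyclo[3.3.0]octan-2-yl]-2-methoxyphenoxy}propane-1,3-diol
Conditions: AcOH/H2O/THF (3:1:1), 40 °C
Reagents that add atoms: none
Why: Mild hydrolysis of the isopropylidene ketal; acetic acid is too weak to ionise the benzylic ethers of the furofuran or the arm carbinol while the phenols are still benzylated.

Step 18
Reactants: 31 bis(benzyl ether) diol
Product: 32 target
Conditions: H2 (1 atm), 10% Pd/C, EtOAc, rt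
Reagents that add atoms: none
Why: Hydrogenolysis of the two aryl benzyl ethers, which cleave much faster than the benzylic C–O bonds of the furofuran and the arm in a neutral aprotic solvent; the reaction is stopped as soon as the second benzyl group is gone.

## Compound list

1 | furfural (furan-2-carbaldehyde) | O=Cc1ccco1 | starting material
2 | 5-hydroxyfuran-2(5H)-one (racemic) | O=C1OC(O)C=C1 | intermediate
3 | (+)-menthol, (1S,2R,5S)-2-isopropyl-5-methylcyclohexan-1-ol | CC(C)[C@H]1CC[C@H](C)C[C@@H]1O | starting material
4 | (5S)-5-{[(1S,2R,5S)-2-isopropyl-5-methylcyclohexyl]oxy}furan-2(5H)-one | O=C1O[C@H](O[C@H]2C[C@@H](C)CC[C@@H]2C(C)C)C=C1 | intermediate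
5 | syringaldehyde (4-hydroxy-3,5-dimethoxybenzaldehyde) | COc1cc(C=O)cc(OC)c1O | starting material
6 | 4-(benzyloxy)-3,5-dimethoxybenzaldehyde | COc1cc(C=O)cc(OC)c1OCc1ccccc1 | intermediate
7 | 2-[4-(benzyloxy)-3,5-dimethoxyphenyl]-1,3-dithiane | COc1cc(C2SCCCS2)cc(OC)c1OCc1ccccc1 | intermediate
8 | 4-bromo-2-methoxyphenol | COc1cc(Br)ccc1O | starting material
9 | (4-bromo-2-methoxyphenoxy)acetic acid | COc1cc(Br)ccc1OCC(=O)O | intermediate
10 | (R)-4-benzyloxazolidin-2-one | O=C1N[C@H](Cc2ccccc2)CO1 | starting material
11 | (4-bromo-2-methoxyphenoxy)acetic pivalic anhydride (not isolated) | COc1cc(Br)ccc1OCC(=O)OC(=O)C(C)(C)C | intermediate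
12 | (R)-4-benzyl-3-[(4-bromo-2-methoxyphenoxy)acetyl]oxazolidin-2-one | COc1cc(Br)ccc1OCC(=O)N1C(=O)OC[C@H]1Cc1ccccc1 | intermediate
13 | 4-(benzyloxy)-3-methoxybenzaldehyde | COc1cc(C=O)ccc1OCc1ccccc1 | starting material
14 | (Z)-dibutylboron enolate of 12 (not isolated) | CCCCB(CCCC)O/C(N1C(=O)OC[C@H]1Cc1ccccc1)=C\Oc1ccc(Br)cc1OC | intermediate
15 | (R)-4-benzyl-3-[(2R,3S)-3-[4-(benzyloxy)-3-methoxyphenyl]-2-(4-bromo-2-methoxyphenoxy)-3-hydroxypropanoyl]oxazolidin-2-one | COc1cc([C@H](O)[C@H](C(=O)N2C(=O)OC[C@H]2Cc2ccccc2)Oc2ccc(Br)cc2OC)ccc1OCc1ccccc1 | intermediate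
16 | (1S,2S)-1-[4-(benzyloxy)-3-methoxyphenyl]-2-(4-bromo-2-methoxyphenoxy)propane-1,3-diol (threo) | COc1cc([C@H](O)[C@H](CO)Oc2ccc(Br)cc2OC)ccc1OCc1ccccc1 | intermediate
17 | (1R,2S)-1-[4-(benzyloxy)-3-methoxyphenyl]-2-(4-bromo-2-methoxyphenoxy)propane-1,3-diyl bis(4-nitrobenzoate) (erythro) | COc1cc([C@@H](OC(=O)c2ccc(cc2)[N+](=O)[O-])[C@H](COC(=O)c2ccc(cc2)[N+](=O)[O-])Oc2ccc(Br)cc2OC)ccc1OCc1ccccc1 | intermediate
18 | (1R,2S)-1-[4-(benzyloxy)-3-methoxyphenyl]-2-(4-bromo-2-methoxyphenoxy)propane-1,3-diol (erythro) | COc1cc([C@@H](O)[C@H](CO)Oc2ccc(Br)cc2OC)ccc1OCc1ccccc1 | intermediate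
19 | (4R,5S)-4-[4-(benzyloxy)-3-methoxyphenyl]-5-(4-bromo-2-methoxyphenoxy)-2,2-dimethyl-1,3-dioxane (trans) | COc1cc([C@H]2OC(C)(C)OC[C@@H]2Oc2ccc(Br)cc2OC)ccc1OCc1ccccc1 | intermediate
20 | aryllithium from 19, lithium in place of bromine (not isolated) | COc1cc([C@H]2OC(C)(C)OC[C@@H]2Oc2ccc([Li])cc2OC)ccc1OCc1ccccc1 | intermediate
21 | 4-{[(4R,5S)-4-[4-(benzyloxy)-3-methoxyphenyl]-2,2-dimethyl-1,3-dioxan-5-yl]oxy}-3-methoxybenzaldehyde | COc1cc([C@H]2OC(C)(C)OC[C@@H]2Oc2ccc(C=O)cc2OC)ccc1OCc1ccccc1 | intermediate
22 | 2-lithio-2-[4-(benzyloxy)-3,5-dimethoxyphenyl]-1,3-dithiane (not isolated) | [Li]C1(SCCCS1)c1cc(OC)c(OCc2ccccc2)c(OC)c1 | intermediate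
23 | lithium (4S,5S)-4-(2-ArS-1,3-dithian-2-yl)-5-(MenO)-4,5-dihydrofuran-2-olate (not isolated) | [Li]OC1=C[C@H](C2(SCCCS2)c2cc(OC)c(OCc3ccccc3)c(OC)c2)[C@@H](O[C@H]2C[C@@H](C)CC[C@@H]2C(C)C)O1 | intermediate
24 | triisopropoxytitanium (4S,5S)-4-(2-ArS-1,3-dithian-2-yl)-5-(MenO)-4,5-dihydrofuran-2-olate (not isolated) | CC(C)O[Ti](OC(C)C)(OC(C)C)OC1=C[C@H](C2(SCCCS2)c2cc(OC)c(OCc3ccccc3)c(OC)c2)[C@@H](O[C@H]2C[C@@H](C)CC[C@@H]2C(C)C)O1 | intermediate
25 | (3R,4S,5S)-4-(2-ArS-1,3-dithian-2-yl)-3-[(R)-hydroxy(ArG)methyl]-5-(MenO)dihydrofuran-2(3H)-one (syn aldol, 7'R) | COc1cc([C@H]2OC(C)(C)OC[C@@H]2Oc2ccc([C@H](O)[C@@H]3C(=O)O[C@H](O[C@H]4C[C@@H](C)CC[C@@H]4C(C)C)[C@H]3C5(SCCCS5)c5cc(OC)c(OCc6ccccc6)c(OC)c5)cc2OC)ccc1OCc1ccccc1 | intermediate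
26 | (3R,4S,5S)-4-(ArS-carbonyl)-3-[(R)-hydroxy(ArG)methyl]-5-(MenO)dihydrofuran-2(3H)-one | COc1cc([C@H]2OC(C)(C)OC[C@@H]2Oc2ccc([C@H](O)[C@@H]3C(=O)O[C@H](O[C@H]4C[C@@H](C)CC[C@@H]4C(C)C)[C@H]3C(=O)c5cc(OC)c(OCc6ccccc6)c(OC)c5)cc2OC)ccc1OCc1ccccc1 | intermediate
27 | (3R,4R,5S)-3-[(R)-hydroxy(ArG)methyl]-4-[(R)-hydroxy(ArS)methyl]-5-(MenO)dihydrofuran-2(3H)-one (not isolated) | COc1cc([C@H]2OC(C)(C)OC[C@@H]2Oc2ccc([C@H](O)[C@@H]3C(=O)O[C@H](O[C@H]4C[C@@H](C)CC[C@@H]4C(C)C)[C@H]3[C@@H](O)c5cc(OC)c(OCc6ccccc6)c(OC)c5)cc2OC)ccc1OCc1ccccc1 | intermediate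
28 | (1R,2S,3S,4R)-1-ArS-4-ArG-2,3-bis(hydroxymethyl)butane-1,4-diol (7R,8S,8'S,7'R) | COc1cc([C@H]2OC(C)(C)OC[C@@H]2Oc2ccc([C@H](O)[C@H](CO)[C@@H](CO)[C@@H](O)c3cc(OC)c(OCc4ccccc4)c(OC)c3)cc2OC)ccc1OCc1ccccc1 | intermediate
29 | 2,3-bis(mesyloxymethyl) derivative of 28 (not isolated) | COc1cc([C@H]2OC(C)(C)OC[C@@H]2Oc2ccc([C@H](O)[C@H](COS(C)(=O)=O)[C@@H](COS(C)(=O)=O)[C@@H](O)c3cc(OC)c(OCc4ccccc4)c(OC)c3)cc2OC)ccc1OCc1ccccc1 | intermediate
30 | (1S,2R,5S,6R)-2-ArS-6-ArG-3,7-dioxabicyclo[3.3.0]octane | COc1cc([C@H]2OC(C)(C)OC[C@@H]2Oc2ccc([C@@H]3OC[C@@H]4[C@H]3CO[C@H]4c3cc(OC)c(OCc5ccccc5)c(OC)c3)cc2OC)ccc1OCc1ccccc1 | intermediate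
31 | (1R,2S)-1-[4-(benzyloxy)-3-methoxyphenyl]-2-{4-[(1S,2R,5S,6R)-6-ArS-3,7-dioxabicyclo[3.3.0]octan-2-yl]-2-methoxyphenoxy}propane-1,3-diol | COc1cc([C@@H](O)[C@H](CO)Oc2ccc([C@@H]3OC[C@@H]4[C@H]3CO[C@H]4c3cc(OC)c(OCc5ccccc5)c(OC)c3)cc2OC)ccc1OCc1ccccc1 | intermediate
32 | (1R,2S)-1-(4-hydroxy-3-methoxyphenyl)-2-{4-[(1S,2R,5S,6R)-6-(4-hydroxy-3,5-dimethoxyphenyl)-3,7-dioxabicyclo[3.3.0]octan-2-yl]-2-methoxyphenoxy}propane-1,3-diol | COc1cc([C@@H](O)[C@H](CO)Oc2ccc([C@@H]3OC[C@@H]4[C@H]3CO[C@H]4c3cc(OC)c(O)c(OC)c3)cc2OC)ccc1O | target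

## Step count and risks

Total step count: 18. Longest linear sequence: 14 steps (8 → 32, steps 5–18).

**Step 13 (key step).** Two things are most likely to go wrong. The first is poor simple diastereoselection at C7', because the syn preference of the titanium enolate has to hold for a hindered lactone enolate next to a quaternary carbon. The second is incomplete or reversible capture of that enolate by the large, electron-rich aldehyde, which would return the protonated conjugate adduct. Some 1,2-addition of the dithiane anion to the lactone carbonyl is also possible.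

Fallback, setting out from 7, 4 and 21 and rejoining at 25: the tandem is split and C7' is set by reduction instead of by the aldol.
- The enolate 23 is quenched with aq NH4Cl to give the conjugate adduct (4S,5S)-4-(2-ArS-1,3-dithian-2-yl)-5-(MenO)dihydrofuran-2(3H)-one F1.
- Aldehyde 21 is oxidised (NaClO2, NaH2PO4, 2-methylbut-2-ene) to the benzoic acid F2 and converted with 1,1'-carbonyldiimidazole into the acyl imidazole F3.
- F1 is deprotonated again (LiN(SiMe3)2, 2.2 equiv, THF, −78 °C) and C-acylated with F3. This irreversible Claisen-type acylation should give the β-keto lactone F4, in which the trans arrangement at the enolisable C8' is the thermodynamic one.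
- Zn(BH4)2 (Et2O/CH2Cl2, −40 → 0 °C) reduces F4 under chelation control. Zinc bridges the ketone and lactone carbonyl oxygens and hydride enters from the side of H8', away from the C8 branch, which should give the syn carbinol 25.
- If capture in the tandem reaction is efficient and only the C7' selectivity is poor, the mixture of 25 and its (7'S) epimer F5 is oxidised with Dess–Martin periodinane (NaHCO3, CH2Cl2) to the same F4 and reduced in the same way.

**Step 15.** Face selectivity at C7 may be poor: the ring carbon C8 is a branched "small" group, so the catalyst may not distinguish it well from the aryl group, and borane bound to the free C7' hydroxyl can reduce the ketone without the catalyst.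

Fallback, setting out from 25 and rejoining at 28: reagent control is replaced by substrate control.
- The C7' hydroxyl is silylated (t-BuMe2SiOTf, 2,6-lutidine) to the silyl ether F6, and the dithiane is hydrolysed as in step 14 to the ketone F7.
- F7 is reduced with LiBH(s-Bu)3 at −78 °C. In the Felkin–Anh model the silyloxybenzyl-bearing C8' branch is now clearly the large group, and hydride attack anti to it should give the 7R carbinol F8.
- LiAlH4 then gives the mono-silylated tetraol F9, and Bu4NF gives 28.

**Step 16.** Competing sulfonylation of the benzylic hydroxyls would be followed by ionisation, with loss of configuration at C7 or C7' and chloride capture.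

Fallback, setting out from 28 and rejoining at 30: activation and closure are separated. 2,4,6-Triisopropylbenzenesulfonyl chloride (pyridine, 0 °C), which discriminates strongly for primary hydroxyls, gives the isolable bis(arenesulfonate) F10. Closure is then carried out with NaH in THF at 0 °C, where the benzylic alkoxides displace the primary sulfonates and no benzylic leaving group is ever present.

**Step 9.** The electron-rich benzylic alkoxyphosphonium may partly ionise, eroding the inversion at C7'' or eliminating towards the enol ether.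

Fallback, setting out from 16 and rejoining at 18: inversion is replaced by oxidation and reduction.
- The primary hydroxyl is silylated (t-BuMe2SiCl, imidazole) to the silyl ether F11.
- Dess–Martin oxidation gives the α-aryloxy ketone F12.
- Zn(BH4)2 reduction through the Cram chelate (zinc between the carbonyl and the α-aryloxy oxygen, hydride from the side of H8'') should give the erythro alcohol F13, and Bu4NF gives 18.

## Further compounds

F1 | step 13 | (4S,5S)-4-(2-ArS-1,3-dithian-2-yl)-5-(MenO)dihydrofuran-2(3H)-one | O=C1C[C@H](C2(SCCCS2)c2cc(OC)c(OCc3ccccc3)c(OC)c2)[C@@H](O[C@H]2C[C@@H](C)CC[C@@H]2C(C)C)O1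
F2 | step 13 | 4-{[(4R,5S)-4-[4-(benzyloxy)-3-methoxyphenyl]-2,2-dimethyl-1,3-dioxan-5-yl]oxy}-3-methoxybenzoic acid | COc1cc([C@H]2OC(C)(C)OC[C@@H]2Oc2ccc(C(=O)O)cc2OC)ccc1OCc1ccccc1
F3 | step 13 | 1-(ArG-carbonyl)imidazole | COc1cc([C@H]2OC(C)(C)OC[C@@H]2Oc2ccc(C(=O)n3ccnc3)cc2OC)ccc1OCc1ccccc1
F4 | step 13 | (3R,4S,5S)-3-(ArG-carbonyl)-4-(2-ArS-1,3-dithian-2-yl)-5-(MenO)dihydrofuran-2(3H)-one | COc1cc([C@H]2OC(C)(C)OC[C@@H]2Oc2ccc(C(=O)[C@@H]3C(=O)O[C@H](O[C@H]4C[C@@H](C)CC[C@@H]4C(C)C)[C@H]3C5(SCCCS5)c5cc(OC)c(OCc6ccccc6)c(OC)c5)cc2OC)ccc1OCc1ccccc1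
F5 | step 13 | (3R,4S,5S)-4-(2-ArS-1,3-dithian-2-yl)-3-[(S)-hydroxy(ArG)methyl]-5-(MenO)dihydrofuran-2(3H)-one (C7' epimer of 25) | COc1cc([C@H]2OC(C)(C)OC[C@@H]2Oc2ccc([C@@H](O)[C@@H]3C(=O)O[C@H](O[C@H]4C[C@@H](C)CC[C@@H]4C(C)C)[C@H]3C5(SCCCS5)c5cc(OC)c(OCc6ccccc6)c(OC)c5)cc2OC)ccc1OCc1ccccc1
F6 | step 15 | 7'-O-tert-butyldimethylsilyl ether of 25 | COc1cc([C@H]2OC(C)(C)OC[C@@H]2Oc2ccc([C@H](O[Si](C)(C)C(C)(C)C)[C@@H]3C(=O)O[C@H](O[C@H]4C[C@@H](C)CC[C@@H]4C(C)C)[C@H]3C5(SCCCS5)c5cc(OC)c(OCc6ccccc6)c(OC)c5)cc2OC)ccc1OCc1ccccc1
F7 | step 15 | 7'-O-tert-butyldimethylsilyl ether of 26 | COc1cc([C@H]2OC(C)(C)OC[C@@H]2Oc2ccc([C@H](O[Si](C)(C)C(C)(C)C)[C@@H]3C(=O)O[C@H](O[C@H]4C[C@@H](C)CC[C@@H]4C(C)C)[C@H]3C(=O)c5cc(OC)c(OCc6ccccc6)c(OC)c5)cc2OC)ccc1OCc1ccccc1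
F8 | step 15 | 7'-O-tert-butyldimethylsilyl ether of 27 (7R carbinol) | COc1cc([C@H]2OC(C)(C)OC[C@@H]2Oc2ccc([C@H](O[Si](C)(C)C(C)(C)C)[C@@H]3C(=O)O[C@H](O[C@H]4C[C@@H](C)CC[C@@H]4C(C)C)[C@H]3[C@@H](O)c5cc(OC)c(OCc6ccccc6)c(OC)c5)cc2OC)ccc1OCc1ccccc1
F9 | step 15 | 7'-O-tert-butyldimethylsilyl ether of 28 | COc1cc([C@H]2OC(C)(C)OC[C@@H]2Oc2ccc([C@H](O[Si](C)(C)C(C)(C)C)[C@H](CO)[C@@H](CO)[C@@H](O)c3cc(OC)c(OCc4ccccc4)c(OC)c3)cc2OC)ccc1OCc1ccccc1
F10 | step 16 | bis(2,4,6-triisopropylbenzenesulfonate) of the two primary hydroxyls of 28 | COc1cc([C@H]2OC(C)(C)OC[C@@H]2Oc2ccc([C@H](O)[C@H](COS(=O)(=O)c3c(C(C)C)cc(C(C)C)cc3C(C)C)[C@@H](COS(=O)(=O)c3c(C(C)C)cc(C(C)C)cc3C(C)C)[C@@H](O)c3cc(OC)c(OCc4ccccc4)c(OC)c3)cc2OC)ccc1OCc1ccccc1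
F11 | step 9 | (1S,2S)-1-[4-(benzyloxy)-3-methoxyphenyl]-2-(4-bromo-2-methoxyphenoxy)-3-(tert-butyldimethylsilyloxy)propan-1-ol | COc1cc([C@H](O)[C@H](CO[Si](C)(C)C(C)(C)C)Oc2ccc(Br)cc2OC)ccc1OCc1ccccc1
F12 | step 9 | (2S)-1-[4-(benzyloxy)-3-methoxyphenyl]-2-(4-bromo-2-methoxyphenoxy)-3-(tert-butyldimethylsilyloxy)propan-1-one | COc1cc(C(=O)[C@H](CO[Si](C)(C)C(C)(C)C)Oc2ccc(Br)cc2OC)ccc1OCc1ccccc1
F13 | step 9 | (1R,2S)-1-[4-(benzyloxy)-3-methoxyphenyl]-2-(4-bromo-2-methoxyphenoxy)-3-(tert-butyldimethylsilyloxy)propan-1-ol | COc1cc([C@@H](O)[C@H](CO[Si](C)(C)C(C)(C)C)Oc2ccc(Br)cc2OC)ccc1OCc1ccccc1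
A1 | alternative 1 | trans-5-[4-(benzyloxy)-3,5-dimethoxyphenyl]-4-({[3-methoxy-4-(triisopropylsilyloxy)phenyl]methoxy}methyl)dihydrofuran-3(2H)-one | COc1cc(COC[C@@H]2C(=O)CO[C@H]2c2cc(OC)c(OCc3ccccc3)c(OC)c2)ccc1O[Si](C(C)C)(C(C)C)C(C)C
A2 | alternative 1 | 8'-hydroxy furofuran with central phenol triisopropylsilyl ether and syringyl benzyl ether | COc1cc([C@@H]2OC[C@@H]3[C@@]2(O)CO[C@H]3c2cc(OC)c(OCc4ccccc4)c(OC)c2)ccc1O[Si](C(C)C)(C(C)C)C(C)C
A3 | alternative 2 | dimethyl 2-[4-(allyloxy)-3-methoxybenzoyl]-3-[4-(benzyloxy)-3,5-dimethoxybenzoyl]succinate (C8 and C8' configurationally labile) | COC(=O)C(C(=O)c1ccc(OCC=C)c(OC)c1)C(C(=O)c1cc(OC)c(OCc2ccccc2)c(OC)c1)C(=O)OC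
A4 | alternative 2 | 2,6-diaryl-3,7-dioxabicyclo[3.3.0]octane-4,8-dione with central phenol allyl ether and syringyl benzyl ether | COc1cc([C@@H]2OC(=O)[C@@H]3[C@H]2C(=O)O[C@H]3c2cc(OC)c(OCc4ccccc4)c(OC)c2)ccc1OCC=C
A5 | alternative 3 | all-trans 1-[4-(benzyloxy)-3-methoxyphenyl]-2-(4-hydroxy-3,5-dimethoxyphenyl)-3,4-bis(hydroxymethyl)cyclobutane | OC[C@@H]1[C@@H](CO)[C@H](c2ccc(OCc3ccccc3)c(OC)c2)[C@H]1c1cc(OC)c(O)c(OC)c1
A6 | alternative 3 | furofuran with free syringyl phenol and central phenol benzyl ether | COc1cc([C@@H]2OC[C@@H]3[C@H]2CO[C@H]3c2cc(OC)c(O)c(OC)c2)ccc1OCc1ccccc1
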